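## Retrosynthetic overview

1. Target 23 ⇐ tetrabenzyl ether 22 (hydrogenolysis) ⇐ the aryl ketone C(=O)–CH bond: acyl anion of aldehyde 1 (Breslow intermediate of a chiral triazolylidene) plus o-quinone methide 21, unmasked on ring A of the complete lignan. This is the last C–C bond and it sets the labile centre.
2. o-Quinone methide precursor 20 ⇐ phenol 18 by boron-templated ortho-hydroxyalkylation with aldehyde 9, then sulfinate exchange.
3. 18 ⇐ trans-selective enolate alkylation of (R)-lactone 7 (Stobbe condensation, asymmetric hydrogenation) with benzylic bromide 17.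
4. 17 ⇐ the same acyl anion plus o-quinone methide union on methyl vanillate 8 with the mirror-image catalyst, then ketone reduction and acid ring closure.
5. Ring order: the butyrolactone (step 3) and the dihydrobenzofuran (step 6) are closed on separate fragments and joined in step 9; no ring is formed afterwards.

Ring A is the guaiacyl ring on the lactone C4 benzyl arm; ring B is the benzo ring of the dihydrobenzofuran. The triazolium catalyst is 2-(pentafluorophenyl)-5a,10b-dihydro-4H,6H-indeno[2,1-b][1,2,4]triazolo[4,3-d][1,4]oxazin-2-ium tetrafluoroborate, C18H11BF9N3O, used as one or the other enantiomer of its cis isomer.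

Assumption: the sense of induction of [Rh(cod)((S,S)-Et-DuPhos)]BF4 is assigned by analogy; if a test run shows the opposite sense, the antipodal catalyst is used at that step and nothing else changes. For the C18H11BF9N3O triazolium salt, a test run settles the choice of enantiomer at each step.

## Route

Step 1
Reactants: 1 4-(benzyloxy)-3-methoxybenzaldehyde; 2 dimethyl succinate
Product: 3 (E)-4-[4-(benzyloxy)-3-methoxyphenyl]-3-(methoxycarbonyl)but-3-enoic acid
Conditions: NaOMe, MeOH, reflux; then aq. HCl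
Reagents that add atoms: none
Why: Stobbe condensation, in which the paraconic lactone intermediate opens by E1cB to the (E)-half-ester with acid and ester already differentiated.

Step 2
Reactants: 3 (E)-half-ester
Product: 5 (R)-4-(4-hydroxy-3-methoxyphenyl)-3-(methoxycarbonyl)butanoic acid, via benzyl ether 4 (not isolated)
Conditions: [Rh(cod)((S,S)-Et-DuPhos)]BF4 (0.5 mol %), NaOMe (10 mol %), H2 (5 atm), MeOH, rt; then 10% Pd/C, H2 (1 atm), rt
Reagents that add atoms: none
Why: Carboxylate-directed asymmetric hydrogenation of a Stobbe itaconate half-ester sets the (R) centre that becomes lactone C4, and the following Pd/C hydrogenolysis frees the ring A phenol in the same pot.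

Step 3
Reactants: 5 (R)-phenol half-ester
Product: 7 (R)-4-(4-hydroxy-3-methoxybenzyl)dihydrofuran-2(3H)-one, via hydroxy acid 6 (not isolated)
Conditions: KOH (2 equiv), EtOH; CaCl2, NaBH4, −10 °C → rt; then 3 M HCl, 50 °C
Reagents that add atoms: none
Why: Chemoselective Ca(BH4)2 reduction of the ester beside the carboxylate salt, then acid lactonisation, with the stereocentre untouched.

Step 4
Reactants: 8 methyl 4-hydroxy-3-methoxybenzoate; 9 (benzyloxy)acetaldehyde
Product: 11 methyl 3-[2-(benzyloxy)-1-(4-methylbenzenesulfonyl)ethyl]-4-hydroxy-5-methoxybenzoate (racemic), via benzodioxaborin 10 (not isolated)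
Conditions: PhB(OH)2 (1.2 equiv), Cl3CCO2H (cat.), toluene, reflux, Dean–Stark; then 4-MeC6H4SO2Na, HCO2H–H2O–THF, 40 °C
Reagents that add atoms: sodium 4-methylbenzenesulfinate, Cc1ccc(cc1)S(=O)[O-].[Na+]
Why: Nagata boron-templated ortho-specific hydroxyalkylation of the phenol, then acid-mediated exchange of the benzylic oxygen for sulfinate through the o-quinone methide; the new centre is racemic and is erased in step 5.

Step 5
Reactants: 11 racemic sulfone; 1 4-(benzyloxy)-3-methoxybenzaldehyde
Product: 13 methyl 3-{(2R)-3-(benzyloxy)-1-[4-(benzyloxy)-3-methoxyphenyl]-1-oxopropan-2-yl}-4-hydroxy-5-methoxybenzoate, via o-quinone methide 12 (not isolated)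
Conditions: triazolium tetrafluoroborate C18H11BF9N3O (15 mol %, using the enantiomer that gives (R)-13), K2CO3 (1.5 equiv), 1 (2 equiv), 4 Å MS, toluene, 0 °C, slow addition of 11
Reagents that add atoms: none
Why: Proposed new method: K2CO3 expels sulfinate from the phenoxide to give o-quinone methide 12 at low concentration while the carbene converts aldehyde 1 into its Breslow intermediate, whose chiral pocket selects one face of the exocyclic CH in a 1,4-addition that rearomatises the ring and sets the (R) centre, and the product sits as its phenoxide, which resists enolisation; the closest known reactions are the racemic thiazolium-carbinol acylation of o-quinone methides and chiral-triazolium intermolecular Stetter reactions.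

Step 6
Reactants: 13 (R)-ketone
Product: 15 methyl (2S,3R)-2-[4-(benzyloxy)-3-methoxyphenyl]-3-[(benzyloxy)methyl]-7-methoxy-2,3-dihydro-1-benzofuran-5-carboxylate, via diol 14 (not isolated)
Conditions: NaBH4, CeCl3·7H2O, MeOH–THF, −40 °C; then 2 M HCl (pH 1), 40 °C
Reagents that add atoms: none
Why: Luche reduction, then acid-promoted ring closure through the p-benzyloxybenzyl cation, which the phenol captures anti to the CH2OBn group under reversible conditions, so both carbinol epimers give the (2S,3R)-trans ring while C3 keeps the configuration from step 5.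

Step 7
Reactants: 15 dihydrobenzofuran ester
Product: 16 [(2S,3R)-2-[4-(benzyloxy)-3-methoxyphenyl]-3-[(benzyloxy)methyl]-7-methoxy-2,3-dihydro-1-benzofuran-5-yl]methanol
Conditions: LiAlH4, THF, 0 °C
Reagents that add atoms: none
Why: Hydride reduction of the aryl ester to the benzylic alcohol; benzyl ethers and the cyclic benzylic ether are inert.

Step 8
Reactants: 16 benzylic alcohol
Product: 17 (2S,3R)-2-[4-(benzyloxy)-3-methoxyphenyl]-3-[(benzyloxy)methyl]-5-(bromomethyl)-7-methoxy-2,3-dihydro-1-benzofuran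
Conditions: CBr4, PPh3, CH2Cl2, 0 °C; used crude
Reagents that add atoms: carbon tetrabromide, BrC(Br)(Br)Br
Why: Appel bromination under neutral conditions, which avoids acid at the cyclic benzylic ether.

Step 9
Reactants: 7 (R)-lactone phenol; 17 benzylic bromide
Product: 18 (3R,4R)-trans-lactone carrying the dihydrobenzofuranylmethyl group of 17 at C3 (full name in the list)
Conditions: 7 (1.1 equiv), LiN(SiMe3)2 (2.3 equiv), THF, −78 °C; then 17, −78 → −50 °C; NH4Cl
Reagents that add atoms: none
Why: Enolate alkylation of the dilithio species, in which the lactone enolate reacts at carbon at −78 °C while the lithium phenoxide stays inert, and the bromide enters anti to the C4 benzyl group to set C3 as (R), trans.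

Step 10
Reactants: 18 trans-lactone phenol; 9 (benzyloxy)acetaldehyde
Product: 20 ring A sulfone of 18 (two epimers at the sulfonyl carbon; full name in the list), via benzodioxaborin 19 (not isolated)
Conditions: PhB(OH)2 (1.2 equiv), Cl3CCO2H (cat.), toluene, reflux, Dean–Stark; then 4-MeC6H4SO2Na, HCO2H–H2O–THF, rt
Reagents that add atoms: sodium 4-methylbenzenesulfinate, Cc1ccc(cc1)S(=O)[O-].[Na+]
Why: The same Nagata hydroxyalkylation and sulfinate exchange as step 4, regiospecific because ring A holds the only free phenol and only one free ortho position; the epimeric centre is erased in step 11.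

Step 11
Reactants: 20 ring A sulfone; 1 4-(benzyloxy)-3-methoxybenzaldehyde
Product: 22 tetrabenzyl ether of the target with the (2S) ketone centre (full name in the list), via o-quinone methide 21 (not isolated)
Conditions: triazolium tetrafluoroborate C18H11BF9N3O (20 mol %, using the enantiomer that gives the (2S) ketone centre), K2CO3 (1.5 equiv), 1 (2 equiv), 4 Å MS, toluene, 0 °C, slow addition of 20
Reagents that add atoms: none
Why: Proposed new method: as in step 5 but with the mirror-image carbene, the Breslow intermediate of 1 adds 1,4 to o-quinone methide 21 on the complete skeleton and sets the (S) centre under catalyst control (the other stereocentres are too remote to interfere), and the mild carbonate and the phenoxide form of the product protect both this centre and the thermodynamically preferred trans-lactone; the closest known reactions are the racemic thiazolium-carbinol acylation of o-quinone methides and chiral-triazolium intermolecular Stetter reactions.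

Step 12
Reactants: 22 tetrabenzyl ether
Product: 23 target CNP0111438.1
Conditions: H2 (1 atm), Pd(OH)2/C, EtOAc–MeOH, rt, stopped at full conversion
Reagents that add atoms: none
Why: Neutral hydrogenolysis of the four benzyl ethers, which avoids the acid or base that would epimerise, dehydrate or retro-aldolise the α-aryl β-hydroxy ketone; the electron-rich aryl ketone and the cyclic benzylic ether react more slowly than O-benzyl groups.

## Compound list

1 | 4-(benzyloxy)-3-methoxybenzaldehyde | COc1cc(C=O)ccc1OCc1ccccc1 | starting material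
2 | dimethyl succinate | COC(=O)CCC(=O)OC | starting material
3 | (E)-4-[4-(benzyloxy)-3-methoxyphenyl]-3-(methoxycarbonyl)but-3-enoic acid | COC(=O)/C(CC(=O)O)=C/c1ccc(OCc2ccccc2)c(OC)c1 | intermediate
4 | (R)-4-[4-(benzyloxy)-3-methoxyphenyl]-3-(methoxycarbonyl)butanoic acid | COC(=O)[C@@H](CC(=O)O)Cc1ccc(OCc2ccccc2)c(OC)c1 | intermediate (not isolated)
5 | (R)-4-(4-hydroxy-3-methoxyphenyl)-3-(methoxycarbonyl)butanoic acid | COC(=O)[C@@H](CC(=O)O)Cc1ccc(O)c(OC)c1 | intermediate
6 | (3R)-4-hydroxy-3-[(4-hydroxy-3-methoxyphenyl)methyl]butanoic acid | OC[C@@H](CC(=O)O)Cc1ccc(O)c(OC)c1 | intermediate (not isolated)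
7 | (R)-4-(4-hydroxy-3-methoxybenzyl)dihydrofuran-2(3H)-one | O=C1OC[C@H](Cc2ccc(O)c(OC)c2)C1 | intermediate
8 | methyl 4-hydroxy-3-methoxybenzoate (methyl vanillate) | COC(=O)c1ccc(O)c(OC)c1 | starting material
9 | (benzyloxy)acetaldehyde | O=CCOCc1ccccc1 | starting material
10 | methyl 4-[(benzyloxy)methyl]-8-methoxy-2-phenyl-4H-1,3,2-benzodioxaborinine-6-carboxylate (racemic) | COC(=O)c1cc(OC)c2c(c1)C(COCc1ccccc1)OB(c1ccccc1)O2 | intermediate (not isolated)
11 | methyl 3-[2-(benzyloxy)-1-(4-methylbenzenesulfonyl)ethyl]-4-hydroxy-5-methoxybenzoate (racemic) | COC(=O)c1cc(OC)c(O)c(c1)C(COCc1ccccc1)S(=O)(=O)c1ccc(C)cc1 | intermediate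
12 | methyl 3-[2-(benzyloxy)ethylidene]-5-methoxy-4-oxocyclohexa-1,5-diene-1-carboxylate | COC(=O)C1=CC(=CCOCc2ccccc2)C(=O)C(OC)=C1 | intermediate (not isolated)
13 | methyl 3-{(2R)-3-(benzyloxy)-1-[4-(benzyloxy)-3-methoxyphenyl]-1-oxopropan-2-yl}-4-hydroxy-5-methoxybenzoate | COC(=O)c1cc(OC)c(O)c(c1)[C@H](COCc1ccccc1)C(=O)c1ccc(OCc2ccccc2)c(OC)c1 | intermediate
14 | methyl 3-{(2R)-3-(benzyloxy)-1-[4-(benzyloxy)-3-methoxyphenyl]-1-hydroxypropan-2-yl}-4-hydroxy-5-methoxybenzoate (carbinol epimers) | COC(=O)c1cc(OC)c(O)c(c1)[C@H](COCc1ccccc1)C(O)c1ccc(OCc2ccccc2)c(OC)c1 | intermediate (not isolated)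
15 | methyl (2S,3R)-2-[4-(benzyloxy)-3-methoxyphenyl]-3-[(benzyloxy)methyl]-7-methoxy-2,3-dihydro-1-benzofuran-5-carboxylate | COC(=O)c1cc(OC)c2c(c1)[C@H](COCc1ccccc1)[C@@H](c1ccc(OCc3ccccc3)c(OC)c1)O2 | intermediate
16 | [(2S,3R)-2-[4-(benzyloxy)-3-methoxyphenyl]-3-[(benzyloxy)methyl]-7-methoxy-2,3-dihydro-1-benzofuran-5-yl]methanol | OCc1cc(OC)c2c(c1)[C@H](COCc1ccccc1)[C@@H](c1ccc(OCc3ccccc3)c(OC)c1)O2 | intermediate
17 | (2S,3R)-2-[4-(benzyloxy)-3-methoxyphenyl]-3-[(benzyloxy)methyl]-5-(bromomethyl)-7-methoxy-2,3-dihydro-1-benzofuran | BrCc1cc(OC)c2c(c1)[C@H](COCc1ccccc1)[C@@H](c1ccc(OCc3ccccc3)c(OC)c1)O2 | intermediate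
18 | (3R,4R)-3-({(2S,3R)-2-[4-(benzyloxy)-3-methoxyphenyl]-3-[(benzyloxy)methyl]-7-methoxy-2,3-dihydro-1-benzofuran-5-yl}methyl)-4-[(4-hydroxy-3-methoxyphenyl)methyl]oxolan-2-one | COc1cc(C[C@H]2COC(=O)[C@@H]2Cc2cc(OC)c3c(c2)[C@H](COCc2ccccc2)[C@@H](c2ccc(OCc4ccccc4)c(OC)c2)O3)ccc1O | intermediate
19 | 2-phenyl-4H-1,3,2-benzodioxaborinine formed on ring A of 18: boron bridges the phenol oxygen and the new benzylic oxygen, C4 carries CH2OBn (epimers at C4) | COc1cc(C[C@H]2COC(=O)[C@@H]2Cc2cc(OC)c3c(c2)[C@H](COCc2ccccc2)[C@@H](c2ccc(OCc4ccccc4)c(OC)c2)O3)cc2c1OB(c1ccccc1)OC2COCc1ccccc1 | intermediate (not isolated)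
20 | (3R,4R)-3-({(2S,3R)-2-[4-(benzyloxy)-3-methoxyphenyl]-3-[(benzyloxy)methyl]-7-methoxy-2,3-dihydro-1-benzofuran-5-yl}methyl)-4-({3-[2-(benzyloxy)-1-(4-methylbenzenesulfonyl)ethyl]-4-hydroxy-5-methoxyphenyl}methyl)oxolan-2-one (epimers at the sulfonyl carbon) | COc1cc(C[C@H]2COC(=O)[C@@H]2Cc2cc(OC)c3c(c2)[C@H](COCc2ccccc2)[C@@H](c2ccc(OCc4ccccc4)c(OC)c2)O3)cc(C(COCc2ccccc2)S(=O)(=O)c2ccc(C)cc2)c1O | intermediate
21 | o-quinone methide of 20: ring A as 6-[2-(benzyloxy)ethylidene]-2-methoxycyclohexa-2,4-dien-1-one carrying the lactone CH2 at C4 | COC1=CC(C[C@H]2COC(=O)[C@@H]2Cc2cc(OC)c3c(c2)[C@H](COCc2ccccc2)[C@@H](c2ccc(OCc4ccccc4)c(OC)c2)O3)=CC(=CCOCc2ccccc2)C1=O | intermediate (not isolated)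
22 | (3R,4R)-3-({(2S,3R)-2-[4-(benzyloxy)-3-methoxyphenyl]-3-[(benzyloxy)methyl]-7-methoxy-2,3-dihydro-1-benzofuran-5-yl}methyl)-4-({3-[(2S)-3-(benzyloxy)-1-[4-(benzyloxy)-3-methoxyphenyl]-1-oxopropan-2-yl]-4-hydroxy-5-methoxyphenyl}methyl)oxolan-2-one | COc1cc(C(=O)[C@H](COCc2ccccc2)c2cc(C[C@H]3COC(=O)[C@@H]3Cc3cc(OC)c4c(c3)[C@H](COCc3ccccc3)[C@@H](c3ccc(OCc5ccccc5)c(OC)c3)O4)cc(OC)c2O)ccc1OCc1ccccc1 | intermediate
23 | (3R,4R)-3-({(2S,3R)-2-(4-hydroxy-3-methoxyphenyl)-3-(hydroxymethyl)-7-methoxy-2,3-dihydro-1-benzofuran-5-yl}methyl)-4-({4-hydroxy-3-[(2S)-3-hydroxy-1-(4-hydroxy-3-methoxyphenyl)-1-oxopropan-2-yl]-5-methoxyphenyl}methyl)oxolan-2-one | COc1cc(C(=O)[C@H](CO)c2cc(C[C@H]3COC(=O)[C@@H]3Cc3cc(OC)c4c(c3)[C@H](CO)[C@@H](c3ccc(O)c(OC)c3)O4)cc(OC)c2O)ccc1O | target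

## Step count and risks

Total steps: 12. Longest linear sequence: 9 (steps 4 to 12, from 8 to 23); the lactone branch is 3 steps (1 to 3) and joins at step 9.

The three steps most likely to fail:

**Step 11.** The catalytic, enantioselective acylation of the o-quinone methide may fail on the full skeleton: the carbene can be trapped by the o-quinone methide, the o-quinone methide can tautomerise to the enol ether, or selectivity can be low. The fallback delivers the acyl anion stoichiometrically and sets the centre by separation. It sets out from 1 and 20. 2-Lithio-4,5-dimethylthiazole (from 4,5-dimethylthiazole and n-BuLi, THF, −78 °C) adds to 1 to give [4-(benzyloxy)-3-methoxyphenyl](4,5-dimethyl-1,3-thiazol-2-yl)methanol F1. Et3SiCl and imidazole convert it into 2-{[4-(benzyloxy)-3-methoxyphenyl][(triethylsilyl)oxy]methyl}-4,5-dimethyl-1,3-thiazole F2, and MeOTf gives 2-{[4-(benzyloxy)-3-methoxyphenyl][(triethylsilyl)oxy]methyl}-3,4,5-trimethyl-1,3-thiazol-3-ium trifluoromethanesulfonate F3. With CsF in CH2Cl2, fluoride removes the silyl group to release the Breslow intermediate and also unmasks the o-quinone methide from 20. The addition gives 22 together with its (2R) ketone epimer F4. These are diastereomers and are separated by preparative HPLC; F4 is re-equilibrated with Et3N and recycled. The fallback comes back to the route at 22.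

**Step 5.** The same new reaction on the monomer may give the ketone in low enantiomeric excess. The fallback sets out from 11 and sets the centre by dynamic kinetic resolution instead of by the carbene. Sulfone 11 is acylated without stereocontrol (thiazolium triflate F3 and CsF, as above) to give racemic methyl 3-{3-(benzyloxy)-1-[4-(benzyloxy)-3-methoxyphenyl]-1-oxopropan-2-yl}-4-hydroxy-5-methoxybenzoate F5. Noyori transfer hydrogenation with RuCl(p-cymene)[(R,R)-TsDPEN] in HCO2H–Et3N reduces one enantiomer while the α-aryl ketone racemises under the amine. The catalyst enantiomer is the one that a test run shows to give the (2R) diol. This gives diol 14 as a single (2R) isomer, and the fallback comes back to the route at 14, which is closed with acid to 15 as in step 6.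

**Step 10.** The late-stage Nagata hydroxyalkylation and the acidic sulfinate exchange may damage the complex substrate or stall. The fallback sets out from 18 and builds the two-carbon handle in separate, milder stages. Ortho-formylation (MgCl2, Et3N, paraformaldehyde, MeCN, reflux) gives the ring A salicylaldehyde F6. BnOCH2MgCl (2.2 equiv, THF, −78 °C) adds to the magnesium-chelated aldehyde in preference to the lactone and gives the ring A 2-(benzyloxy)-1-hydroxyethyl diol F7. Brief treatment with 4-MeC6H4SO2Na in HCO2H–H2O at rt converts F7 into the sulfone, and the fallback comes back to the route at 20.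

## Further compounds

F1 | step 11 | [4-(benzyloxy)-3-methoxyphenyl](4,5-dimethyl-1,3-thiazol-2-yl)methanol (racemic) | COc1cc(C(O)c2nc(C)c(C)s2)ccc1OCc1ccccc1
F2 | step 11 | 2-{[4-(benzyloxy)-3-methoxyphenyl][(triethylsilyl)oxy]methyl}-4,5-dimethyl-1,3-thiazole (racemic) | COc1cc(C(O[Si](CC)(CC)CC)c2nc(C)c(C)s2)ccc1OCc1ccccc1
F3 | step 11 | 2-{[4-(benzyloxy)-3-methoxyphenyl][(triethylsilyl)oxy]methyl}-3,4,5-trimethyl-1,3-thiazol-3-ium trifluoromethanesulfonate (racemic) | COc1cc(C(O[Si](CC)(CC)CC)c2sc(C)c(C)[n+]2C)ccc1OCc1ccccc1.[O-]S(=O)(=O)C(F)(F)F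
F4 | step 11 | (2R) ketone epimer of 22 | COc1cc(C(=O)[C@@H](COCc2ccccc2)c2cc(C[C@H]3COC(=O)[C@@H]3Cc3cc(OC)c4c(c3)[C@H](COCc3ccccc3)[C@@H](c3ccc(OCc5ccccc5)c(OC)c3)O4)cc(OC)c2O)ccc1OCc1ccccc1
F5 | step 5 | methyl 3-{3-(benzyloxy)-1-[4-(benzyloxy)-3-methoxyphenyl]-1-oxopropan-2-yl}-4-hydroxy-5-methoxybenzoate (racemic 13) | COC(=O)c1cc(OC)c(O)c(c1)C(COCc1ccccc1)C(=O)c1ccc(OCc2ccccc2)c(OC)c1
F6 | step 10 | 5-{[(3R,4R)-4-({(2S,3R)-2-[4-(benzyloxy)-3-methoxyphenyl]-3-[(benzyloxy)methyl]-7-methoxy-2,3-dihydro-1-benzofuran-5-yl}methyl)-5-oxooxolan-3-yl]methyl}-2-hydroxy-3-methoxybenzaldehyde | COc1cc(C[C@H]2COC(=O)[C@@H]2Cc2cc(OC)c3c(c2)[C@H](COCc2ccccc2)[C@@H](c2ccc(OCc4ccccc4)c(OC)c2)O3)cc(C=O)c1O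
F7 | step 10 | (3R,4R)-3-({(2S,3R)-2-[4-(benzyloxy)-3-methoxyphenyl]-3-[(benzyloxy)methyl]-7-methoxy-2,3-dihydro-1-benzofuran-5-yl}methyl)-4-({3-[2-(benzyloxy)-1-hydroxyethyl]-4-hydroxy-5-methoxyphenyl}methyl)oxolan-2-one (carbinol epimers) | COc1cc(C[C@H]2COC(=O)[C@@H]2Cc2cc(OC)c3c(c2)[C@H](COCc2ccccc2)[C@@H](c2ccc(OCc4ccccc4)c(OC)c2)O3)cc(C(O)COCc2ccccc2)c1O
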